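**Plan**

- Retrosynthesis: the 3-O-acyl/2-OH pair goes back to a 2α,3α-epoxide opened by the dienoic acid. Ring B is cut at C6=C7 (aldol condensation) and C9=C10 (dehydrogenation). Ring A is cut at C5–C10 and C2–C3.
- Enabling feature: in ring A the quaternary C5 sits between C4 and C6, and C3 is the other neighbour of C4. With C4 as a ketone and C6 as an ester carbonyl, C5 is a doubly activated donor for C10 (β-carbon of an enal that ends in C2), and C3 is a methyl-ketone carbon that condenses with C2. The C4 methyl marks the helper carbonyl; the ester oxygen ties C6 to C8 as a temporary δ-lactone.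
- Forward order: (R)-glycidol → tethered keto ester/enal (steps 1–4) → lactone and ring A in one Michael/aldol condensation (step 5) → C4 methyl (steps 6–7) → lactone opened, ring B closed (steps 8–10) → epoxide, dienone (steps 11–12) → union with the acid, deprotection (steps 16–17).
- Stereochemistry: C8 from (R)-glycidol sets C10 and C5 in step 5. C4 follows from C5 (anti addition of MeLi, inverting hydride delivery). C2 and C3 follow from C5 (α-epoxidation, trans-diaxial opening). C8 and C10 are later flattened to sp2. The side-chain centre comes from (S)-2-methylbutan-1-ol.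

Key step: step 5

Remark: core carbons carry eremophilane numbers (ring A = C1–C5, C10; ring B = C5–C10; C14 = methyl on C5, C15 = methyl on C4), β is the face of the C5 methyl, and compounds 5 and 7 are taken as both epimers at the acidic α-carbon because that centre is re-formed in step 5.

**Step 1**
Reactants: 1 (R)-glycidol
Product: 2 (S)-2-[(methoxymethoxy)methyl]oxirane
Conditions: MOMCl, i-Pr2NEt, CH2Cl2, 0 °C to rt
Reagents that add atoms: chloromethyl methyl ether, COCCl
Why: O-alkylation of the primary alcohol with the chloromethyl ether under amine base (acetal protection) leaves the epoxide and its stereocentre, the later C8, untouched.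

**Step 2**
Reactants: 2 (S)-2-[(methoxymethoxy)methyl]oxirane
Product: 3 (S)-1-(methoxymethoxy)pent-4-en-2-ol
Conditions: vinylmagnesium bromide, CuI (10 mol%), THF, −40 °C to −20 °C
Reagents that add atoms: vinylmagnesium bromide, C=C[Mg]Br
Why: copper-catalysed Grignard opening of a terminal epoxide is an SN2 attack at the unsubstituted carbon, so the carbinol centre keeps its configuration while the chain gains C10 as a vinyl group.

**Step 3**
Reactants: 3 (S)-1-(methoxymethoxy)pent-4-en-2-ol; 4 methyl 2-methyl-3-oxobutanoate
Product: 5 (S)-1-(methoxymethoxy)pent-4-en-2-yl 2-methyl-3-oxobutanoate (both α-epimers)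
Conditions: DMAP (0.3 equiv), toluene, reflux, 4 Å molecular sieves (removal of MeOH)
Reagents that add atoms: none
Why: DMAP-catalysed transesterification of an enolisable β-keto ester (through the acylketene) is a standard way to place an acetoacetate on a secondary alcohol, and the α-carbon is a labile centre that is set anew in step 5.

**Step 4**
Reactants: 5 keto ester; 6 (E)-but-2-enal
Product: 7 (S,E)-1-(methoxymethoxy)-6-oxohex-4-en-2-yl 2-methyl-3-oxobutanoate (both α-epimers)
Conditions: second-generation Hoveyda–Grubbs catalyst C31H38Cl2N2ORu (3 mol%), crotonaldehyde (5 equiv), CH2Cl2, 40 °C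
Reagents that add atoms: none
Why: olefin cross-metathesis of a terminal alkene with crotonaldehyde should give the (E)-enal and propene, and ruthenium carbenes tolerate β-keto esters and acetals.

**Step 5**
Reactants: 7 tethered keto ester enal
Product: 10 trans-fused enone lactone (3-[(methoxymethoxy)methyl]-8a-methyl-3,4,4a,5-tetrahydro-1H-isochromene-1,8(8aH)-dione), via Michael adduct 8 (not isolated), via ketol 9 (not isolated)
Conditions: LiCl (1.0 equiv), Et3N (1.0 equiv), MeCN, 0 °C to rt; then pyrrolidine (0.3 equiv), AcOH (0.6 equiv), 40 °C, same flask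
Reagents that add atoms: none
Why: LiCl/Et3N soft enolisation gives the chelated lithium enolate of the β-keto ester, whose carbon C5 adds to C10 of the tethered (E)-enal (intramolecular Michael addition), and pyrrolidinium acetate then condenses the methyl-ketone carbon C3 with the freed C2 aldehyde and dehydrates the ketol to the C2=C3 enone (aldol condensation). The closest known reactions are the Robinson annulation and the amine-catalysed Michael/aldol condensation of β-keto esters with enals to cyclohexenones, here run on a keto ester tethered through its ester oxygen. The temporary δ-lactone closes 6-exo-trig, and ring A closes 6-(enolendo)-exo-trig followed by E1cB dehydration. C10 is set by the glycidol-derived C8 through a chair transition state with the CH2OMOM group and the enal both equatorial, and C5 is set by the U-shaped chelated enolate, which keeps the acetyl group exo (equatorial) and the methyl on the tether side (axial), so that ring A should fuse trans (C5 methyl β, H-10 α). The step needs C-attack by C5 before the keto acid can leave C8 by vinylogous β-elimination, which the weak tertiary amine (no dienamine) and the late addition of the secondary amine are meant to secure. Regiochemistry is fixed by the substrate: C5 is the only doubly activated carbon, the ketone can enolise only toward C3, and only the six-membered aldol ring is within reach.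

**Step 6**
Reactants: 10 enone lactone
Product: 12 tertiary allylic methyl carbonate (4α-methyl, 4β-OCO2Me), via lithium alkoxide 11 (not isolated)
Conditions: MeLi (1.1 equiv), THF, −78 °C; then ClCO2Me, −78 °C to 0 °C
Reagents that add atoms: methyllithium, [Li]C; methyl chloroformate, COC(=O)Cl
Why: methyllithium adds 1,2 to the enone (carbonyl addition; the ketone has no α-hydrogen on its sp3 side and should outpace the hindered lactone at −78 °C) from the α face, anti to the axial C5 methyl, so the alkoxide oxygen is β and is trapped at once by O-acylation.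

**Step 7**
Reactants: 12 tertiary allylic carbonate
Product: 13 lactone with C2=C3 alkene and 4β-methyl (3-[(methoxymethoxy)methyl]-8,8a-dimethyl-3,4,4a,5,8,8a-hexahydro-1H-isochromen-1-one)
Conditions: Pd(OAc)2 (5 mol%), n-Bu3P (20 mol%), HCO2NH4 (3 equiv), THF, 40 °C
Reagents that add atoms: none
Why: Tsuji–Trost ionisation by zerovalent palladium anti to the β-carbonate, then formate decarboxylation and hydride transfer from palladium to the more substituted allyl terminus (palladium-catalysed formate hydrogenolysis), should put H-4 on the α face, leave the C4 methyl β (cis to the C5 methyl) and return the double bond to C2=C3.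

**Step 8**
Reactants: 13 lactone
Product: 14 diol ((2S)-1-[6-(hydroxymethyl)-5,6-dimethylcyclohex-3-en-1-yl]-3-(methoxymethoxy)propan-2-ol)
Conditions: LiAlH4, THF, 0 °C
Reagents that add atoms: none
Why: hydride reduction of the lactone to the diol takes out the temporary ring and frees C6 and C8 for ring B, while the isolated alkene and the acetal are inert.

**Step 9**
Reactants: 14 diol
Product: 15 keto aldehyde (6-[3-(methoxymethoxy)-2-oxopropyl]-1,2-dimethylcyclohex-3-ene-1-carbaldehyde)
Conditions: Dess–Martin periodinane (3 equiv), NaHCO3, CH2Cl2, rt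
Reagents that add atoms: none
Why: Dess–Martin oxidation should convert the neopentyl primary and the secondary alcohol to the aldehyde and the ketone in one pot under buffered conditions, and the C8 stereocentre is spent here.

**Step 10**
Reactants: 15 keto aldehyde
Product: 17 ring B enone (3-(methoxymethoxy)-4a,5-dimethyl-4a,5,8,8a-tetrahydronaphthalen-2(1H)-one), via ketol 16 (not isolated)
Conditions: NaOMe (0.3 equiv), MeOH, 0 °C to rt
Reagents that add atoms: none
Why: intramolecular aldol condensation (6-(enolendo)-exo-trig) of the α-alkoxy ketone carbon C7 onto the non-enolisable C6 aldehyde closes ring B, because the other enolate (C9) could only form a four-membered ring, and E1cB loss of water gives the 2-alkoxy enone.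

**Step 11**
Reactants: 17 ring B enone
Product: 18 2α,3α-epoxy enone
Conditions: mCPBA (1.05 equiv), NaHCO3, CH2Cl2, 0 °C
Reagents that add atoms: 3-chloroperoxybenzoic acid, OOC(=O)c1cccc(Cl)c1
Why: Prilezhaev epoxidation should pick the isolated C2=C3 bond over the carbonyl-conjugated one and come from the α face, anti to the axial C5 methyl and the C4 methyl.

**Step 12**
Reactants: 18 epoxy enone
Product: 19 2α,3α-epoxy dienone
Conditions: IBX (2.5 equiv), 4-methoxypyridine N-oxide (2.5 equiv), DMSO, rt to 40 °C
Reagents that add atoms: none
Why: IBX dehydrogenation of the enone through its only enolisable position C9 removes H-9 and the tertiary H-10 under non-basic conditions, which gives the cross-conjugated dienone and erases the relay stereocentre C10.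

**Step 13**
Reactants: 20 (S)-2-methylbutan-1-ol
Product: 21 (S)-2-methylbutanal
Conditions: TEMPO (10 mol%), PhI(OAc)2 (1.1 equiv), CH2Cl2, rt; used as its solution
Reagents that add atoms: none
Why: oxoammonium (TEMPO) oxidation stops at the aldehyde under non-basic conditions, so the α-stereocentre should not racemise.

**Step 14**
Reactants: 21 (S)-2-methylbutanal; 22 triethyl 4-phosphonocrotonate
Product: 23 ethyl (2E,4E,6S)-6-methylocta-2,4-dienoate
Conditions: 22, LiN(SiMe3)2, THF, −78 °C; then 21, −78 °C to 0 °C
Reagents that add atoms: none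
Why: vinylogous Horner–Wadsworth–Emmons olefination with the preformed lithium phosphonate at low temperature should give the (2E,4E)-dienoate without touching the α-stereocentre of the aldehyde.

**Step 15**
Reactants: 23 dienoate ester
Product: 24 (2E,4E,6S)-6-methylocta-2,4-dienoic acid
Conditions: LiOH, THF/MeOH/H2O, rt; then 1 M HCl
Reagents that add atoms: lithium hydroxide, [Li+].[OH-]
Why: saponification of the ethyl ester, the stereocentre being remote from any acidic position.

**Step 16**
Reactants: 19 epoxy dienone; 24 dienoic acid
Product: 25 7-O-methoxymethyl septeremophilane G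
Conditions: 24 (1.5 equiv), racemic N,N′-bis(3,5-di-tert-butylsalicylidene)-1,2-cyclohexanediaminocobalt C36H52CoN2O2 (10 mol%, divalent cobalt, oxidised by air in the flask to the trivalent cobalt carboxylate), i-Pr2NEt (1 equiv), t-BuOMe, air, rt
Reagents that add atoms: none
Why: cobalt-salen-catalysed addition of a carboxylic acid to an epoxide is an SN2 opening, and the Fürst–Plattner rule (trans-diaxial opening of the half-chair held by the axial C5 methyl and the planar ring B) should direct the carboxylate to C3 from the β face, giving the 3β-ester and the 2α-hydroxyl.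

**Step 17**
Reactants: 25 7-O-methoxymethyl septeremophilane G
Product: 26 septeremophilane G
Conditions: HCl (0.1 M, from AcCl), MeOH, 0 °C to rt
Reagents that add atoms: none
Why: acid-catalysed acetal exchange with methanol removes the methoxymethyl group from the enol oxygen under conditions expected to be too mild for ester exchange, acyl migration (trans-diaxial) or dienone–phenol rearrangement.

**Compound list**

1 | (R)-glycidol, (R)-oxiran-2-ylmethanol | OC[C@@H]1CO1 | starting material
2 | (S)-2-[(methoxymethoxy)methyl]oxirane | COCOC[C@@H]1CO1 | intermediate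
3 | (S)-1-(methoxymethoxy)pent-4-en-2-ol | COCOC[C@@H](O)CC=C | intermediate
4 | methyl 2-methyl-3-oxobutanoate (racemic) | COC(=O)C(C)C(C)=O | starting material
5 | (S)-1-(methoxymethoxy)pent-4-en-2-yl 2-methyl-3-oxobutanoate (both α-epimers) | CC(=O)C(C)C(=O)O[C@H](COCOC)CC=C | intermediate
6 | (E)-but-2-enal (crotonaldehyde) | C/C=C/C=O | starting material
7 | (S,E)-1-(methoxymethoxy)-6-oxohex-4-en-2-yl 2-methyl-3-oxobutanoate (both α-epimers) | CC(=O)C(C)C(=O)O[C@H](COCOC)C/C=C/C=O | intermediate
8 | Michael adduct, 2-[3-acetyl-6-[(methoxymethoxy)methyl]-3-methyl-2-oxooxan-4-yl]acetaldehyde (3-methyl axial; 4-CH2CHO and 6-CH2OMOM equatorial) | COCOC[C@@H]1C[C@H](CC=O)[C@@](C)(C(C)=O)C(=O)O1 | intermediate (not isolated)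
9 | ketol, 6-hydroxy-3-[(methoxymethoxy)methyl]-8a-methylhexahydro-1H-isochromene-1,8(8aH)-dione (trans-fused; carbinol configuration not fixed) | COCOC[C@@H]1C[C@@H]2CC(O)CC(=O)[C@@]2(C)C(=O)O1 | intermediate (not isolated)
10 | 3-[(methoxymethoxy)methyl]-8a-methyl-3,4,4a,5-tetrahydro-1H-isochromene-1,8(8aH)-dione (trans-fused: C5 methyl β, H-10 α; CH2OMOM β, equatorial) | COCOC[C@@H]1C[C@@H]2CC=CC(=O)[C@@]2(C)C(=O)O1 | intermediate
11 | lithium alkoxide of the 4β-hydroxy-4α-methyl adduct | COCOC[C@@H]1C[C@@H]2CC=C[C@](C)([O-])[C@@]2(C)C(=O)O1.[Li+] | intermediate (not isolated)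
12 | tertiary allylic methyl carbonate (4α-methyl, 4β-OCO2Me) | COCOC[C@@H]1C[C@@H]2CC=C[C@](C)(OC(=O)OC)[C@@]2(C)C(=O)O1 | intermediate
13 | 3-[(methoxymethoxy)methyl]-8,8a-dimethyl-3,4,4a,5,8,8a-hexahydro-1H-isochromen-1-one (4β- and 5β-methyl, H-10 α, C2=C3) | COCOC[C@@H]1C[C@@H]2CC=C[C@H](C)[C@@]2(C)C(=O)O1 | intermediate
14 | (2S)-1-[6-(hydroxymethyl)-5,6-dimethylcyclohex-3-en-1-yl]-3-(methoxymethoxy)propan-2-ol | COCOC[C@@H](O)C[C@@H]1CC=C[C@H](C)[C@@]1(C)CO | intermediate
15 | 6-[3-(methoxymethoxy)-2-oxopropyl]-1,2-dimethylcyclohex-3-ene-1-carbaldehyde | COCOCC(=O)C[C@@H]1CC=C[C@H](C)[C@@]1(C)C=O | intermediate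
16 | ring B ketol (C6 carbinol and C7 configurations not fixed) | C1=CC[C@H]2CC(=O)C(OCOC)C(O)[C@]2(C)[C@H]1C | intermediate (not isolated)
17 | 3-(methoxymethoxy)-4a,5-dimethyl-4a,5,8,8a-tetrahydronaphthalen-2(1H)-one (trans-fused) | C1=CC[C@H]2CC(=O)C(OCOC)=C[C@]2(C)[C@H]1C | intermediate
18 | 2α,3α-epoxy enone | O1[C@@H]2[C@H]1C[C@H]3CC(=O)C(OCOC)=C[C@]3(C)[C@H]2C | intermediate
19 | 2α,3α-epoxy dienone | O1[C@@H]2[C@H]1CC3=CC(=O)C(OCOC)=C[C@]3(C)[C@H]2C | intermediate
20 | (S)-2-methylbutan-1-ol | CC[C@H](C)CO | starting material
21 | (S)-2-methylbutanal | CC[C@H](C)C=O | intermediate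
22 | triethyl 4-phosphonocrotonate | CCOC(=O)/C=C/CP(=O)(OCC)OCC | starting material
23 | ethyl (2E,4E,6S)-6-methylocta-2,4-dienoate | CC[C@H](C)/C=C/C=C/C(=O)OCC | intermediate
24 | (2E,4E,6S)-6-methylocta-2,4-dienoic acid | CC[C@H](C)/C=C/C=C/C(=O)O | intermediate
25 | 7-O-methoxymethyl septeremophilane G | CC[C@H](C)/C=C/C=C/C(=O)O[C@H]1[C@H](O)CC2=CC(=O)C(OCOC)=C[C@]2(C)[C@H]1C | intermediate
26 | septeremophilane G | CC[C@H](C)/C=C/C=C/C(=O)O[C@H]1[C@H](O)CC2=CC(=O)C(O)=C[C@]2(C)[C@H]1C | target

**Step count and risks**

Total steps: 17. Longest linear sequence: 14 (steps 1–12, 16, 17); the acid branch (steps 13–15) joins at step 16.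

Step 5. The keto acid may leave C8 by vinylogous β-elimination before the C–C bond forms, or facial discrimination at C5 may be poor in the lactone-forming transition state. The fallback sets out from 3 and returns at 10; it gives up the tether and sets C10 with a chiral amine. Alcohol 3 is silylated (TBSCl, imidazole) to the silyl ether F1, and cross-metathesis with 6 gives the enal F2. Michael addition of keto ester 4 under (S)-α,α-diphenylprolinol trimethylsilyl ether catalysis, followed by pyrrolidinium acetate aldol condensation, gives the cyclohexenone ester F3 after separation from its C5 epimer. HF·pyridine and then p-TsOH close the δ-lactone to 10.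

Step 16. Opening at the hindered C3 may be sluggish, attack may leak to C2, or the epoxide may isomerise to an allylic alcohol through the vinylogous C1 enolate. The fallback sets out from 19 and returns at 26; it uses water as the small nucleophile and makes the ester by acylation. Dilute HClO4 in THF/H2O at 0 °C opens 19 trans-diaxially to the 2α,3β-diol F4. TESCl/imidazole silylates the less hindered 2-hydroxyl to the silyl ether F5. Yamaguchi esterification with 24 acylates the axial 3-hydroxyl to the ester F6. HCl in methanol then removes the silyl and methoxymethyl groups to give 26.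

Step 7. The pseudo-equatorial tertiary carbonate may ionise slowly, β-hydride elimination may give a diene, or hydride may be delivered to C2. The fallback sets out from 11 and returns at 13; it brings hydrogen to C4 by a sigmatropic shift instead of by palladium. Alkoxide 11 is quenched with aqueous NH4Cl to the tertiary alcohol F7. Pyridinium chlorochromate, C5H5NH[CrO3Cl], effects the Babler–Dauben oxidative transposition to the transposed enone F8. Luche reduction (NaBH4, CeCl3·7H2O) gives the 2β-allylic alcohol F9. Mitsunobu reaction with 2-nitrobenzenesulfonylhydrazide (PPh3, DEAD, −30 °C) gives the hydrazide F10, which on warming loses the sulfinic acid to the allylic diazene F11 and then dinitrogen, with suprafacial transfer of hydrogen to the α face of C4, which gives 13.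

**Further compounds**

F1 | step 5 | (S)-tert-butyl{[1-(methoxymethoxy)pent-4-en-2-yl]oxy}dimethylsilane | COCOC[C@@H](O[Si](C)(C)C(C)(C)C)CC=C
F2 | step 5 | (S,E)-5-(tert-butyldimethylsilyloxy)-6-(methoxymethoxy)hex-2-enal | COCOC[C@@H](O[Si](C)(C)C(C)(C)C)C/C=C/C=O
F3 | step 5 | methyl 6-[(2S)-2-(tert-butyldimethylsilyloxy)-3-(methoxymethoxy)propyl]-1-methyl-2-oxocyclohex-3-ene-1-carboxylate (C5 methyl β, H-10 α) | COCOC[C@@H](O[Si](C)(C)C(C)(C)C)C[C@@H]1CC=CC(=O)[C@@]1(C)C(=O)OC
F4 | step 16 | 7-O-methoxymethyl 2α,3β-diol of the dienone core | O[C@H]1[C@H](O)CC2=CC(=O)C(OCOC)=C[C@]2(C)[C@H]1C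
F5 | step 16 | 2-O-triethylsilyl ether of F4 | O[C@H]1[C@H](O[Si](CC)(CC)CC)CC2=CC(=O)C(OCOC)=C[C@]2(C)[C@H]1C
F6 | step 16 | 2-O-triethylsilyl-7-O-methoxymethyl septeremophilane G | CC[C@H](C)/C=C/C=C/C(=O)O[C@H]1[C@H](O[Si](CC)(CC)CC)CC2=CC(=O)C(OCOC)=C[C@]2(C)[C@H]1C
F7 | step 7 | tertiary allylic alcohol (4β-hydroxy-4α-methyl lactone) | COCOC[C@@H]1C[C@@H]2CC=C[C@](C)(O)[C@@]2(C)C(=O)O1
F8 | step 7 | transposed enone (C2 ketone, C3=C4 with C4 methyl) | COCOC[C@@H]1C[C@@H]2CC(=O)C=C(C)[C@@]2(C)C(=O)O1
F9 | step 7 | 2β-allylic alcohol | COCOC[C@@H]1C[C@@H]2C[C@H](O)C=C(C)[C@@]2(C)C(=O)O1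
F10 | step 7 | 2α-N-(2-nitrobenzenesulfonyl)hydrazide | COCOC[C@@H]1C[C@@H]2C[C@@H](N(N)S(=O)(=O)c3ccccc3[N+](=O)[O-])C=C(C)[C@@]2(C)C(=O)O1
F11 | step 7 | 2α-allylic diazene | COCOC[C@@H]1C[C@@H]2C[C@@H](N=N)C=C(C)[C@@]2(C)C(=O)O1
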